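The carbocycle (C4a, C5, C6, C7, C8, C8a; isochromene numbering) is disconnected across C4a–C8a and C7–C8. Its α′-hydroxy enone, C4a=C5–C6(=O)–C7(OH), is a ring-opened 3-oxyfuran: in the precursor the C7 oxygen bridges C7 and C4a. The key step is therefore an enantioselective copper-catalysed Diels–Alder reaction between a 2-methyl-3-siloxy-5-pentenynylfuran and an (E)-β-aroyloxy acrylimide that already carries the protected orsellinate. It forms both bonds, sets C7, C8 and C8a in one operation and stores the enone as a silyl enol ether. Imide reduction, fluoride-triggered bridge opening and gold-catalysed 6-endo closure of the pyran ring onto the alkyne complete the target.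

Key step: step 8

Remark: atom labels follow the target, C1H2–O2–C3(propenyl)=C4–C4a=C5–C6(=O)–C7(OH)(CH3)–C8(O-ester)–C8a. The lactate stereocentre of 6 is erased in step 4, so either enantiomer of 6 serves. The sense of the copper catalyst is assigned by analogy with its behaviour toward simple acrylimides.

Step 1
Reactants: 1 1,4-bis(trimethylsilyl)buta-1,3-diyne, 2 (E)-1-bromoprop-1-ene
Product: 5 trimethyl[(E)-hept-5-ene-1,3-diyn-1-yl]silane, via lithium 4-(trimethylsilyl)buta-1,3-diyn-1-ide 3 (not isolated), via bromo[4-(trimethylsilyl)buta-1,3-diyn-1-yl]zinc 4 (not isolated)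
Conditions: MeLi·LiBr (1.0 equiv), THF, −78 °C → rt; ZnBr2, 0 °C; then 2, Pd(PPh3)4 (3 mol %), rt
Reagents that add atoms: none
Why: Methyllithium cleaves one C–Si bond of the bis-silyl diyne, and the derived alkynylzinc couples with the alkenyl bromide with retention of the E geometry (Negishi coupling).

Step 2
Reactants: 5 trimethyl[(E)-hept-5-ene-1,3-diyn-1-yl]silane, 6 ethyl (S)-2-[(tert-butyldimethylsilyl)oxy]propanoate
Product: 8 (2S,8E)-2-[(tert-butyldimethylsilyl)oxy]dec-8-ene-4,6-diyn-3-one, via lithium (E)-hept-5-ene-1,3-diyn-1-ide 7 (not isolated)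
Conditions: 5, MeLi·LiBr, THF, 0 °C → rt; then 6, BF3·OEt2, THF, −78 °C; aq. NH4Cl
Reagents that add atoms: none
Why: Desilylative lithiation gives the enediynyl anion, whose BF3-mediated addition to the α-siloxy ester should stop at the ynone because the tetrahedral adduct persists at −78 °C (alkynylation of an ester).

Step 3
Reactants: 8 (2S,8E)-2-[(tert-butyldimethylsilyl)oxy]dec-8-ene-4,6-diyn-3-one
Product: 10 2-methyl-5-[(E)-pent-3-en-1-yn-1-yl]furan-3(2H)-one, via (2S,8E)-2-hydroxydec-8-ene-4,6-diyn-3-one 9 (not isolated)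
Conditions: TBAF (1.1 equiv), THF, −20 → 0 °C; aq. NH4Cl
Reagents that add atoms: none
Why: Fluoride frees the α′-alkoxide, which should add to the β-carbon of the ynone in a 5-endo-dig oxa-Michael cyclisation to give the furan-3(2H)-one, whose C2 configuration is not controlled and need not be.

Step 4
Reactants: 10 2-methyl-5-[(E)-pent-3-en-1-yn-1-yl]furan-3(2H)-one
Product: 11 triisopropyl({2-methyl-5-[(E)-pent-3-en-1-yn-1-yl]furan-3-yl}oxy)silane
Conditions: TIPSOTf, Et3N, CH2Cl2, 0 °C
Reagents that add atoms: triisopropylsilyl trifluoromethanesulfonate (TIPSOTf), CC(C)[Si](C(C)C)(C(C)C)OS(=O)(=O)C(F)(F)F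
Why: Soft enolisation and O-silylation of the furanone (silyl enol ether formation) is driven by aromatisation to the furan and removes the C2 stereocentre.

Step 5
Reactants: 12 orsellinic acid (2,4-dihydroxy-6-methylbenzoic acid)
Product: 14 2,4-bis[(tert-butyldimethylsilyl)oxy]-6-methylbenzoic acid, via tert-butyldimethylsilyl 2,4-bis[(tert-butyldimethylsilyl)oxy]-6-methylbenzoate 13 (not isolated)
Conditions: TBSCl (3.5 equiv), imidazole, DMF, rt → 40 °C; then AcOH/THF/H2O, rt
Reagents that add atoms: tert-butyldimethylsilyl chloride (TBSCl), CC(C)(C)[Si](C)(C)Cl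
Why: Exhaustive silylation followed by selective hydrolysis of the labile silyl ester should leave the two aryl silyl ethers and the free acid (protection of phenols).

Step 6
Reactants: 15 propiolic acid, 16 oxazolidin-2-one
Product: 19 3-propioloyloxazolidin-2-one, via propiolic pivalic anhydride 17 (not isolated), via lithium 2-oxooxazolidin-3-ide 18 (not isolated)
Conditions: 15, pivaloyl chloride, Et3N, THF, −78 °C; 16, n-BuLi, THF, −78 °C; combine, −78 → −20 °C
Reagents that add atoms: none
Why: N-acylation of the lithiated oxazolidinone by the mixed anhydride at low temperature, where amine addition to the alkyne is slow, should give the ynimide.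

Step 7
Reactants: 19 3-propioloyloxazolidin-2-one, 14 2,4-bis[(tert-butyldimethylsilyl)oxy]-6-methylbenzoic acid
Product: 20 (E)-3-oxo-3-(2-oxooxazolidin-3-yl)prop-1-en-1-yl 2,4-bis[(tert-butyldimethylsilyl)oxy]-6-methylbenzoate
Conditions: N-methylmorpholine (10 mol %), CH2Cl2, 0 °C → rt
Reagents that add atoms: none
Why: Amine-catalysed conjugate addition of the carboxylic acid to the ynimide (oxa-Michael addition through a β-ammonium acrylate) should give the thermodynamically preferred E enol ester.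

Step 8
Reactants: 11 triisopropyl({2-methyl-5-[(E)-pent-3-en-1-yn-1-yl]furan-3-yl}oxy)silane, 20 (E)-3-oxo-3-(2-oxooxazolidin-3-yl)prop-1-en-1-yl 2,4-bis[(tert-butyldimethylsilyl)oxy]-6-methylbenzoate
Product: 21 (1R,4R,5R,6R)-1-methyl-5-(2-oxooxazolidine-3-carbonyl)-4-[(E)-pent-3-en-1-yn-1-yl]-2-[(triisopropylsilyl)oxy]-7-oxabicyclo[2.2.1]hept-2-en-6-yl 2,4-bis[(tert-butyldimethylsilyl)oxy]-6-methylbenzoate (imide endo, aroyloxy exo)
Conditions: [Cu((R,R)-t-Bu-box)](SbF6)2 (10 mol %; t-Bu-box = 2,2′-(propane-2,2-diyl)bis[(4R)-4-tert-butyl-4,5-dihydrooxazole]), 4 Å molecular sieves, CH2Cl2, −78 °C; used cold and without delay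
Reagents that add atoms: none
Why: The divalent copper centre binds both imide carbonyls of 20 in the s-cis form, and the electron-rich furan 11 adds across its 2- and 5-positions in a normal-demand, concerted but asynchronous [4+2] cycloaddition (C7–C8 bond leading) that creates the C7–C8 and C4a–C8a bonds together; the closest known reaction type is the bis(oxazoline)copper-catalysed Diels–Alder reaction of furans and of siloxydienes with acryloyl oxazolidinones. The carbocycle is closed in cycloaddition mode and is born as a 7-oxanorbornene in which the furan oxygen bridges C7 and C4a and the C6 carbonyl is stored as the C5=C6 silyl enol ether. C8 and C8a are fixed by the catalyst: by analogy with the established sense of this catalyst family the (R,R)-ligand leaves open the Si face of the imide α-carbon, and the trans relation of the two centres is carried over from the E alkene. C7 follows from the endo orientation of the copper-bound carbonyl, which puts the aroyloxy group exo, syn to the bridging oxygen that becomes the C7 hydroxyl, while the fourth centre at C4a is only temporary. The step needs regioselectivity, secured by the 3-siloxy group that makes the methyl-bearing furan carbon the nucleophilic terminus bonding to the imide β-carbon, and endo and facial selectivity, secured by two-point binding in the square-planar complex at −78 °C.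

Step 9
Reactants: 21 (1R,4R,5R,6R)-1-methyl-5-(2-oxooxazolidine-3-carbonyl)-4-[(E)-pent-3-en-1-yn-1-yl]-2-[(triisopropylsilyl)oxy]-7-oxabicyclo[2.2.1]hept-2-en-6-yl 2,4-bis[(tert-butyldimethylsilyl)oxy]-6-methylbenzoate
Product: 22 (1R,4S,5R,6R)-5-(hydroxymethyl)-1-methyl-4-[(E)-pent-3-en-1-yn-1-yl]-2-[(triisopropylsilyl)oxy]-7-oxabicyclo[2.2.1]hept-2-en-6-yl 2,4-bis[(tert-butyldimethylsilyl)oxy]-6-methylbenzoate
Conditions: LiBH4, H2O (1 equiv), Et2O/THF, 0 °C
Reagents that add atoms: none
Why: Hydride should reduce the activated exocyclic imide carbonyl to the primary alcohol (reductive removal of the oxazolidinone) much faster than the di-ortho-substituted aryl ester, while the silyl enol ether keeps C6 masked and no stereocentre is touched.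

Step 10
Reactants: 22 (1R,4S,5R,6R)-5-(hydroxymethyl)-1-methyl-4-[(E)-pent-3-en-1-yn-1-yl]-2-[(triisopropylsilyl)oxy]-7-oxabicyclo[2.2.1]hept-2-en-6-yl 2,4-bis[(tert-butyldimethylsilyl)oxy]-6-methylbenzoate
Product: 24 (1R,2R,6R)-2-hydroxy-6-(hydroxymethyl)-2-methyl-3-oxo-5-[(E)-pent-3-en-1-yn-1-yl]cyclohex-4-en-1-yl 2,4-dihydroxy-6-methylbenzoate, via 7-oxanorbornan-2-one 23 (not isolated)
Conditions: TBAF/AcOH (1:1, 4 equiv), THF, 0 °C → rt
Reagents that add atoms: none
Why: Buffered fluoride cleaves the enol and aryl silyl ethers, and the unmasked C6 ketone should enolise toward C5 and expel the bridging oxygen from C4a (E1cB β-elimination), which gives the C4a=C5–C6 enone and leaves the oxygen on C7 as the tertiary alcohol with its configuration intact.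

Step 11
Reactants: 24 (1R,2R,6R)-2-hydroxy-6-(hydroxymethyl)-2-methyl-3-oxo-5-[(E)-pent-3-en-1-yn-1-yl]cyclohex-4-en-1-yl 2,4-dihydroxy-6-methylbenzoate
Product: 25 berkazaphilone C, (7R,8R,8aR)-7-hydroxy-7-methyl-6-oxo-3-[(E)-prop-1-en-1-yl]-6,7,8,8a-tetrahydro-1H-isochromen-8-yl 2,4-dihydroxy-6-methylbenzoate
Conditions: Ph3PAuNTf2 (5 mol %), CH2Cl2, rt
Reagents that add atoms: none
Why: π-Activation of the alkyne by the monovalent gold catalyst should trigger 6-endo-dig hydroalkoxylation by the primary alcohol at C3, the alkyne carbon that is both the δ-position of the ynenone and the one stabilised by the propenyl group, and protodeauration gives the conjugated enol ether without touching a stereocentre.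

Compound list
1 | 1,4-bis(trimethylsilyl)buta-1,3-diyne | C[Si](C)(C)C#CC#C[Si](C)(C)C | starting material
2 | (E)-1-bromoprop-1-ene | C/C=C/Br | starting material
3 | lithium 4-(trimethylsilyl)buta-1,3-diyn-1-ide | [Li]C#CC#C[Si](C)(C)C | intermediate (not isolated)
4 | bromo[4-(trimethylsilyl)buta-1,3-diyn-1-yl]zinc | Br[Zn]C#CC#C[Si](C)(C)C | intermediate (not isolated)
5 | trimethyl[(E)-hept-5-ene-1,3-diyn-1-yl]silane | C/C=C/C#CC#C[Si](C)(C)C | intermediate
6 | ethyl (S)-2-[(tert-butyldimethylsilyl)oxy]propanoate | C[C@H](O[Si](C)(C)C(C)(C)C)C(=O)OCC | starting material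
7 | lithium (E)-hept-5-ene-1,3-diyn-1-ide | [Li]C#CC#C/C=C/C | intermediate (not isolated)
8 | (2S,8E)-2-[(tert-butyldimethylsilyl)oxy]dec-8-ene-4,6-diyn-3-one | C[C@H](O[Si](C)(C)C(C)(C)C)C(=O)C#CC#C/C=C/C | intermediate
9 | (2S,8E)-2-hydroxydec-8-ene-4,6-diyn-3-one (formed as its alkoxide) | C[C@H](O)C(=O)C#CC#C/C=C/C | intermediate (not isolated)
10 | 2-methyl-5-[(E)-pent-3-en-1-yn-1-yl]furan-3(2H)-one (C2 not controlled) | CC1OC(C#C/C=C/C)=CC1=O | intermediate
11 | triisopropyl({2-methyl-5-[(E)-pent-3-en-1-yn-1-yl]furan-3-yl}oxy)silane | Cc1oc(C#C/C=C/C)cc1O[Si](C(C)C)(C(C)C)C(C)C | intermediate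
12 | orsellinic acid (2,4-dihydroxy-6-methylbenzoic acid) | Cc1cc(O)cc(O)c1C(=O)O | starting material
13 | tert-butyldimethylsilyl 2,4-bis[(tert-butyldimethylsilyl)oxy]-6-methylbenzoate | Cc1cc(O[Si](C)(C)C(C)(C)C)cc(O[Si](C)(C)C(C)(C)C)c1C(=O)O[Si](C)(C)C(C)(C)C | intermediate (not isolated)
14 | 2,4-bis[(tert-butyldimethylsilyl)oxy]-6-methylbenzoic acid | Cc1cc(O[Si](C)(C)C(C)(C)C)cc(O[Si](C)(C)C(C)(C)C)c1C(=O)O | intermediate
15 | propiolic acid | C#CC(=O)O | starting material
16 | oxazolidin-2-one | O=C1NCCO1 | starting material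
17 | propiolic pivalic anhydride | C#CC(=O)OC(=O)C(C)(C)C | intermediate (not isolated)
18 | lithium 2-oxooxazolidin-3-ide | [Li]N1CCOC1=O | intermediate (not isolated)
19 | 3-propioloyloxazolidin-2-one | C#CC(=O)N1CCOC1=O | intermediate
20 | (E)-3-oxo-3-(2-oxooxazolidin-3-yl)prop-1-en-1-yl 2,4-bis[(tert-butyldimethylsilyl)oxy]-6-methylbenzoate | Cc1cc(O[Si](C)(C)C(C)(C)C)cc(O[Si](C)(C)C(C)(C)C)c1C(=O)O/C=C/C(=O)N1CCOC1=O | intermediate
21 | (1R,4R,5R,6R)-1-methyl-5-(2-oxooxazolidine-3-carbonyl)-4-[(E)-pent-3-en-1-yn-1-yl]-2-[(triisopropylsilyl)oxy]-7-oxabicyclo[2.2.1]hept-2-en-6-yl 2,4-bis[(tert-butyldimethylsilyl)oxy]-6-methylbenzoate | C[C@]12O[C@](C#C/C=C/C)(C=C1O[Si](C(C)C)(C(C)C)C(C)C)[C@H](C(=O)N3CCOC3=O)[C@H]2OC(=O)c2c(C)cc(O[Si](C)(C)C(C)(C)C)cc2O[Si](C)(C)C(C)(C)C | intermediate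
22 | (1R,4S,5R,6R)-5-(hydroxymethyl)-1-methyl-4-[(E)-pent-3-en-1-yn-1-yl]-2-[(triisopropylsilyl)oxy]-7-oxabicyclo[2.2.1]hept-2-en-6-yl 2,4-bis[(tert-butyldimethylsilyl)oxy]-6-methylbenzoate | C[C@]12O[C@](C#C/C=C/C)(C=C1O[Si](C(C)C)(C(C)C)C(C)C)[C@H](CO)[C@H]2OC(=O)c2c(C)cc(O[Si](C)(C)C(C)(C)C)cc2O[Si](C)(C)C(C)(C)C | intermediate
23 | (1R,4R,5R,6R)-5-(hydroxymethyl)-1-methyl-2-oxo-4-[(E)-pent-3-en-1-yn-1-yl]-7-oxabicyclo[2.2.1]heptan-6-yl 2,4-dihydroxy-6-methylbenzoate | C[C@]12O[C@](C#C/C=C/C)(CC1=O)[C@H](CO)[C@H]2OC(=O)c2c(C)cc(O)cc2O | intermediate (not isolated)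
24 | (1R,2R,6R)-2-hydroxy-6-(hydroxymethyl)-2-methyl-3-oxo-5-[(E)-pent-3-en-1-yn-1-yl]cyclohex-4-en-1-yl 2,4-dihydroxy-6-methylbenzoate | C/C=C/C#CC1=CC(=O)[C@](C)(O)[C@H](OC(=O)c2c(C)cc(O)cc2O)[C@H]1CO | intermediate
25 | berkazaphilone C, (7R,8R,8aR)-7-hydroxy-7-methyl-6-oxo-3-[(E)-prop-1-en-1-yl]-6,7,8,8a-tetrahydro-1H-isochromen-8-yl 2,4-dihydroxy-6-methylbenzoate | C/C=C/C1=CC2=CC(=O)[C@](C)(O)[C@H](OC(=O)c3c(C)cc(O)cc3O)[C@H]2CO1 | target

Total step count: 11. Longest linear sequence: 8 steps (steps 1, 2, 3, 4, 8, 9, 10, 11).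

Steps most likely to fail

Step 8. Under the cationic Lewis acid the cycloaddition may lose its concerted character. A Michael-type zwitterion could transfer silicon or expel the β-aroyloxy group from the copper enolate, and endo or facial discrimination may be incomplete. The fallback moves stereocontrol from the catalyst to a covalently bound auxiliary and leaves out the strong Lewis acid. It sets out from 11, 14 and 15. Acid 15 is joined to commercial (S)-4-benzyloxazolidin-2-one as in step 6 to give (S)-4-benzyl-3-propioloyloxazolidin-2-one F1. Acid 14 is added as in step 7 to give (E)-3-[(S)-4-benzyl-2-oxooxazolidin-3-yl]-3-oxoprop-1-en-1-yl 2,4-bis[(tert-butyldimethylsilyl)oxy]-6-methylbenzoate F2. F2 and furan 11 are combined without catalyst (concentrated in toluene, 0–25 °C) or with MgBr2·OEt2 as a weak two-point binder. In the chelated s-cis form the benzyl group covers the Re face of the α-carbon, so the Si face should react as required. The endo adducts are diastereomers, so the auxiliary-bearing analogue of 21, adduct F3, can be separated even if selectivity is modest. LiBH4 reduction of F3 as in step 9 comes back to the route at 22.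

Step 11. The alcohol may attack the wrong alkyne carbon (5-exo closure), or the gold catalyst may isomerise the propenyl group or engage a second hydroxyl. The fallback uses an amine relay and sets out from 24. Pyrrolidine adds intermolecularly to C3, the δ-carbon of the ynenone, under purely electronic control (conjugate 1,6-addition, THF, rt). This gives the push–pull dienaminone (1R,2R,6R)-2-hydroxy-6-(hydroxymethyl)-2-methyl-3-oxo-5-[(3E)-2-(pyrrolidin-1-yl)penta-1,3-dien-1-yl]cyclohex-4-en-1-yl 2,4-dihydroxy-6-methylbenzoate F4. Brief treatment with pyridinium p-toluenesulfonate in CH2Cl2 lets the primary alcohol displace pyrrolidine at C3 by 6-exo-trig addition–elimination. This comes back to the route at 25.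

Step 9. Hydride may attack the ring carbonyl of the hindered imide (endocyclic cleavage), reduce the aryl ester or trigger its shift to the new alkoxide, or the adduct may undergo cycloreversion on handling. The fallback splits the operation in two and sets out from 21. Lithium ethanethiolate (EtSH, n-BuLi, THF, 0 °C) displaces the oxazolidinone at the exocyclic carbonyl to give the S-ethyl thioester F5. NaBH4 in EtOH/THF at 0 °C should then reduce the thioester, but not the hindered benzoate, and comes back to the route at 22.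

Further compounds
F1 | step 8 | (S)-4-benzyl-3-propioloyloxazolidin-2-one | C#CC(=O)N1[C@@H](Cc2ccccc2)COC1=O
F2 | step 8 | (E)-3-[(S)-4-benzyl-2-oxooxazolidin-3-yl]-3-oxoprop-1-en-1-yl 2,4-bis[(tert-butyldimethylsilyl)oxy]-6-methylbenzoate | Cc1cc(O[Si](C)(C)C(C)(C)C)cc(O[Si](C)(C)C(C)(C)C)c1C(=O)O/C=C/C(=O)N1[C@@H](Cc2ccccc2)COC1=O
F3 | step 8 | (1R,4R,5R,6R)-5-[(S)-4-benzyl-2-oxooxazolidine-3-carbonyl]-1-methyl-4-[(E)-pent-3-en-1-yn-1-yl]-2-[(triisopropylsilyl)oxy]-7-oxabicyclo[2.2.1]hept-2-en-6-yl 2,4-bis[(tert-butyldimethylsilyl)oxy]-6-methylbenzoate | C[C@]12O[C@](C#C/C=C/C)(C=C1O[Si](C(C)C)(C(C)C)C(C)C)[C@H](C(=O)N3[C@@H](Cc4ccccc4)COC3=O)[C@H]2OC(=O)c2c(C)cc(O[Si](C)(C)C(C)(C)C)cc2O[Si](C)(C)C(C)(C)C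
F4 | step 11 | (1R,2R,6R)-2-hydroxy-6-(hydroxymethyl)-2-methyl-3-oxo-5-[(3E)-2-(pyrrolidin-1-yl)penta-1,3-dien-1-yl]cyclohex-4-en-1-yl 2,4-dihydroxy-6-methylbenzoate | C/C=C/C(N1CCCC1)=CC1=CC(=O)[C@](C)(O)[C@H](OC(=O)c2c(C)cc(O)cc2O)[C@H]1CO
F5 | step 9 | (1R,4R,5R,6R)-5-[(ethylsulfanyl)carbonyl]-1-methyl-4-[(E)-pent-3-en-1-yn-1-yl]-2-[(triisopropylsilyl)oxy]-7-oxabicyclo[2.2.1]hept-2-en-6-yl 2,4-bis[(tert-butyldimethylsilyl)oxy]-6-methylbenzoate | C[C@]12O[C@](C#C/C=C/C)(C=C1O[Si](C(C)C)(C(C)C)C(C)C)[C@H](C(=O)SCC)[C@H]2OC(=O)c2c(C)cc(O[Si](C)(C)C(C)(C)C)cc2O[Si](C)(C)C(C)(C)C
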